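**Retrosynthetic overview**

1. The target is a cis,cis-germacranolide. The last operations put on the two isobutyrates and unveil the C14 aldehyde; the ten-membered ring is closed at C9–C10 by an intramolecular Nozaki–Hiyama–Kishi reaction of a (Z)-2-iodoalkene onto a C9 aldehyde.
2. The α-methylene-γ-butyrolactone (O–C6 and C11–C7 bonds, both stereocenters C6 and C7, the exocyclic methylene) is made in one palladium-catalysed annulation of 2-bromoacrylic acid onto an acyclic (4Z,6E)-diene.
3. Enabling feature: the lactone oxygen sits on C6, which is allylic to the ring alkene C4=C5 and vicinal to C7, the carbon that bears the acrylate α-carbon C11. O–C6–C7–C11 is therefore the 1,2-carbo-oxygenation pattern of a C4=C5–C6=C7 diene, closed through a π-allyl unit C4–C5–C6 to the five-membered lactone ring.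
4. The diene comes from Suzuki coupling of a (Z)-alkenyl iodide (carbocupration of propyne, sets 4Z) with an (E)-alkenyl boronate made from (S)-but-3-ene-1,2-diol (source of C8).
5. Order of ring formation: γ-lactone (step 5), then the ten-membered carbocycle (step 10).

Key step: step 5

Remark on locants: C1–C15 are germacranolide locants (lactone O on C6; C7 bears C11(=C13)–C12(=O); C8 and C9 carry the esters; C10 carries C14; C4 carries methyl C15). TBS = tert-butyldimethylsilyl.
Remark on chemistry: in step 10 the (S)-configured sulfonamide ligand is assumed to be the antipode matched to the 9S carbinol; if the sense is the reverse, its enantiomer is used in the same way.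

**Step 1**
Reactants: 1 but-3-en-1-ylmagnesium bromide; 2 propyne; 3 iodine
Product: 5 (1Z)-1-iodo-2-methylhexa-1,5-diene, via alkenylcopper 4 (not isolated)
Conditions: 1 (in Et2O), CuBr·SMe2 (1 equiv), Et2O/Me2S, −45 °C; propyne, −25 °C; then I2, THF, −45 → 0 °C
Reagents that add atoms: propyne (2), CC#C; iodine (3), II
Why: Normant carbocupration adds the alkylcopper syn across propyne with the alkyl group on the internal carbon, and iodinolysis of the (Z)-alkenylcopper proceeds with retention, so the Z geometry of the later C4=C5 alkene is fixed here.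

**Step 2**
Reactants: 6 (2S)-but-3-ene-1,2-diol; 7 tert-butyldimethylsilyl chloride
Product: 8 (2S)-1,2-bis(TBS-oxy)but-3-ene
Conditions: TBSCl (2.5 equiv), imidazole, DMF, 0 → 23 °C
Reagents that add atoms: tert-butyldimethylsilyl chloride (7), CC(C)(C)[Si](C)(C)Cl
Why: Standard silylation of both hydroxyls with imidazole as base; the C8 stereocenter comes from the chiral pool and is not touched.

**Step 3**
Reactants: 8 (2S)-1,2-bis(TBS-oxy)but-3-ene; 9 4,4,5,5-tetramethyl-2-vinyl-1,3,2-dioxaborolane
Product: 10 2-[(1E,3S)-3,4-bis(TBS-oxy)but-1-en-1-yl]-4,4,5,5-tetramethyl-1,3,2-dioxaborolane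
Conditions: 9 (3 equiv), second-generation Hoveyda–Grubbs catalyst (5 mol %), CH2Cl2, 40 °C
Reagents that add atoms: 4,4,5,5-tetramethyl-2-vinyl-1,3,2-dioxaborolane (9), C=CB1OC(C)(C)C(C)(C)O1
Why: Olefin cross-metathesis of a terminal alkene with the vinyl boronate should give the (E)-alkenyl boronate under thermodynamic control, with the allylic stereocenter not involved.

**Step 4**
Reactants: 5 (1Z)-1-iodo-2-methylhexa-1,5-diene; 10 2-[(1E,3S)-3,4-bis(TBS-oxy)but-1-en-1-yl]-4,4,5,5-tetramethyl-1,3,2-dioxaborolane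
Product: 11 (2S,3E,5Z)-1,2-bis(TBS-oxy)-6-methyldeca-3,5,9-triene
Conditions: Pd(dppf)Cl2 (5 mol %), aq. K3PO4 (3 equiv), THF, degassed, 23 °C
Reagents that add atoms: none
Why: Suzuki–Miyaura coupling of an alkenyl iodide with an alkenyl boronate proceeds with retention at both partners and so should give the (3E,5Z)-diene; room temperature keeps transmetalation ahead of any carbopalladation of the remote vinyl group.

**Step 5**
Reactants: 11 (2S,3E,5Z)-1,2-bis(TBS-oxy)-6-methyldeca-3,5,9-triene; 12 2-bromoprop-2-enoic acid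
Product: 13 (4S,5R)-4-[(1S)-1,2-bis(TBS-oxy)ethyl]-3-methylidene-5-[(1Z)-2-methylhexa-1,5-dien-1-yl]oxolan-2-one
Conditions: 12 (1.5 equiv), Pd(OAc)2 (10 mol %), P(2-furyl)3 (20 mol %), Ag2CO3 (1.5 equiv), MeCN, 60 °C
Reagents that add atoms: 2-bromoprop-2-enoic acid (12), C=C(Br)C(=O)O
Why: Zerovalent palladium (from Pd(OAc)2 and the phosphine) inserts into the C–Br bond of the 2-bromoacrylate, Ag2CO3 removes bromide so that the carboxylate stays on the metal, the alkenylpalladium adds syn across C6=C7 of the diene with C11 going to the less substituted terminus C7, and the resulting π-allylpalladium (C4–C5–C6) is closed by C–O bond formation at C6 with release of zerovalent palladium. The closest known reaction type is the Larock-type palladium-catalysed heteroannulation of 1,3-dienes by aryl and vinylic halides that carry a carboxylic acid, here run with 2-bromoacrylic acid so that the α-methylene lactone arrives complete. The lactone ring closes by attack of the palladium-bound carboxylate oxygen on the proximal allyl terminus (reductive elimination from a six-membered oxapalladacycle), which gives the five-membered ring at secondary C6 in preference to a seven-membered ring at tertiary C4. C7 is controlled by the C8 stereocenter: in the four-centre insertion the C8–H bond lies in the diene plane, the C8–OSi bond is anti to the incoming C11 and the CH2OSi group points outward (Felkin-type arrangement with minimal allylic strain), which gives the 7,8-erythro relation; C6 is controlled by the 6E geometry, because C11 and O are delivered to the same face of that alkene (net syn addition), which fixes the 6,7-trans lactone, also the more stable isomer should allyl carboxylate ionisation make the closure reversible. The step needs regioselectivity (C7 rather than C4 for carbon, C6 rather than C4 for oxygen), chemoselectivity for the diene over the isolated vinyl group (only the diene gives a stabilised π-allyl) and retention of the 4Z alkene, which is secured because syn/anti exchange at C4 would need a tertiary σ-palladium species and is slower than the intramolecular closure.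

**Step 6**
Reactants: 13 (4S,5R)-4-[(1S)-1,2-bis(TBS-oxy)ethyl]-3-methylidene-5-[(1Z)-2-methylhexa-1,5-dien-1-yl]oxolan-2-one; 14 prop-2-enal
Product: 15 (2E,6Z)-7-[(2R,3S)-3-[(1S)-1,2-bis(TBS-oxy)ethyl]-4-methylidene-5-oxooxolan-2-yl]-6-methylhepta-2,6-dienal
Conditions: acrolein (5 equiv), second-generation Hoveyda–Grubbs catalyst (5 mol %), CH2Cl2, 40 °C
Reagents that add atoms: prop-2-enal (14), C=CC=O
Why: Olefin cross-metathesis of the monosubstituted alkene with acrolein should give the E-enal, while the trisubstituted C4=C5 alkene and the electron-poor 1,1-disubstituted lactone methylene are poor metathesis partners.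

**Step 7**
Reactants: 15 (2E,6Z)-7-[(2R,3S)-3-[(1S)-1,2-bis(TBS-oxy)ethyl]-4-methylidene-5-oxooxolan-2-yl]-6-methylhepta-2,6-dienal; 3 iodine
Product: 16 (2Z,6Z)-7-[(2R,3S)-3-[(1S)-1,2-bis(TBS-oxy)ethyl]-4-methylidene-5-oxooxolan-2-yl]-2-iodo-6-methylhepta-2,6-dienal
Conditions: I2 (2 equiv), pyridine/CH2Cl2, 0 → 23 °C; aq. Na2S2O3 work-up
Reagents that add atoms: iodine (3), II
Why: Amine-mediated α-iodination of an enal (conjugate addition of pyridine, iodination of the enolate, elimination) should give the (Z)-2-iodoenal with iodine cis to the chain, and the much less electrophilic methylene lactone and the isolated trisubstituted alkene are expected to stay untouched.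

**Step 8**
Reactants: 16 (2Z,6Z)-7-[(2R,3S)-3-[(1S)-1,2-bis(TBS-oxy)ethyl]-4-methylidene-5-oxooxolan-2-yl]-2-iodo-6-methylhepta-2,6-dienal; 17 trimethyl orthoformate
Product: 19 (4S,5R)-4-[(1S)-1-(TBS-oxy)-2-hydroxyethyl]-5-[(1Z,5Z)-6-iodo-7,7-dimethoxy-2-methylhepta-1,5-dien-1-yl]-3-methylideneoxolan-2-one, via dimethyl acetal 18 (not isolated)
Conditions: HC(OMe)3 (5 equiv), CSA (10 mol %), MeOH/CH2Cl2, 0 °C, then 0 → 23 °C until the primary silyl ether is cleaved; Et3N quench
Reagents that add atoms: trimethyl orthoformate (17), COC(OC)OC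
Why: Acid-catalysed acetalisation of the aldehyde with the orthoformate is followed in the same pot by acid methanolysis of the primary silyl ether, which is much faster than that of the hindered secondary one at C8.

**Step 9**
Reactants: 19 (4S,5R)-4-[(1S)-1-(TBS-oxy)-2-hydroxyethyl]-5-[(1Z,5Z)-6-iodo-7,7-dimethoxy-2-methylhepta-1,5-dien-1-yl]-3-methylideneoxolan-2-one
Product: 20 (2S)-2-(TBS-oxy)-2-[(2R,3S)-2-[(1Z,5Z)-6-iodo-7,7-dimethoxy-2-methylhepta-1,5-dien-1-yl]-4-methylidene-5-oxooxolan-3-yl]acetaldehyde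
Conditions: Dess–Martin periodinane, pyridine, CH2Cl2, 0 → 23 °C; used crude
Reagents that add atoms: none
Why: Dess–Martin oxidation under pyridine buffer leaves the acetal, the alkenyl iodide and the lactone alone, and the α-silyloxy aldehyde is used at once so that C8 should not epimerise.

**Step 10**
Reactants: 20 (2S)-2-(TBS-oxy)-2-[(2R,3S)-2-[(1Z,5Z)-6-iodo-7,7-dimethoxy-2-methylhepta-1,5-dien-1-yl]-4-methylidene-5-oxooxolan-3-yl]acetaldehyde
Product: 21 (3aS,4S,5S,6E,10Z,11aR)-4-(TBS-oxy)-6-(dimethoxymethyl)-5-hydroxy-10-methyl-3-methylidene-3a,4,5,8,9,11a-hexahydrocyclodeca[b]furan-2(3H)-one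
Conditions: CrCl2 (6 equiv), (S)-N-[2-(4-isopropyl-4,5-dihydro-1,3-oxazol-2-yl)-6-methylphenyl]methanesulfonamide (6.6 equiv), Et3N (6.6 equiv), NiCl2 (20 mol %), THF/MeCN, slow addition of 20 to 0.002 M, 23 °C; aqueous work-up
Reagents that add atoms: none
Why: Nozaki–Hiyama–Kishi reaction, in which nickel-catalysed formation of the alkenylchromium from the (Z)-iodide occurs with retention of geometry and its addition to the aldehyde at high dilution closes the ten-membered ring at C9–C10, with the new carbinol C9 set by reagent control from the chiral sulfonamide ligand on chromium while lactone, acetal and silyl ether are tolerated.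

**Step 11**
Reactants: 21 (3aS,4S,5S,6E,10Z,11aR)-4-(TBS-oxy)-6-(dimethoxymethyl)-5-hydroxy-10-methyl-3-methylidene-3a,4,5,8,9,11a-hexahydrocyclodeca[b]furan-2(3H)-one
Product: 22 (3aR,4S,5S,6E,10Z,11aR)-6-(dimethoxymethyl)-4,5-dihydroxy-10-methyl-3-methylidene-3a,4,5,8,9,11a-hexahydrocyclodeca[b]furan-2(3H)-one
Conditions: n-Bu4NF/AcOH (1:1, 3 equiv), THF, 0 → 23 °C
Reagents that add atoms: none
Why: Fluoride desilylation buffered with acetic acid removes the secondary silyl ether without freeing a C8 alkoxide, so relactonisation to the 8,12-olide is avoided and the acetal stays in place.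

**Step 12**
Reactants: 22 (3aR,4S,5S,6E,10Z,11aR)-6-(dimethoxymethyl)-4,5-dihydroxy-10-methyl-3-methylidene-3a,4,5,8,9,11a-hexahydrocyclodeca[b]furan-2(3H)-one; 23 2-methylpropanoic anhydride
Product: 24 (3aS,4S,5S,6E,10Z,11aR)-6-(dimethoxymethyl)-10-methyl-3-methylidene-2-oxo-2,3,3a,4,5,8,9,11a-octahydrocyclodeca[b]furan-4,5-diyl bis(2-methylpropanoate)
Conditions: isobutyric anhydride (4 equiv), Et3N, DMAP (20 mol %), CH2Cl2, 23 °C
Reagents that add atoms: 2-methylpropanoic anhydride (23), CC(C)C(=O)OC(=O)C(C)C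
Why: DMAP-catalysed acylation esterifies both secondary hydroxyls, and because the two esters are the same any acyl migration between O8 and O9 is of no consequence.

**Step 13**
Reactants: 24 (3aS,4S,5S,6E,10Z,11aR)-6-(dimethoxymethyl)-10-methyl-3-methylidene-2-oxo-2,3,3a,4,5,8,9,11a-octahydrocyclodeca[b]furan-4,5-diyl bis(2-methylpropanoate); 25 water
Product: 26 (3aS,4S,5S,6E,10Z,11aR)-6-formyl-10-methyl-3-methylidene-2-oxo-2,3,3a,4,5,8,9,11a-octahydrocyclodeca[b]furan-4,5-diyl bis(2-methylpropanoate)
Conditions: PPTS (20 mol %), acetone/H2O (9:1), 40 °C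
Reagents that add atoms: water (25), O
Why: Mild acid hydrolysis of the dimethyl acetal unveils the conjugated aldehyde last, when both hydroxyls are acylated and no lactol can form, and the esters and the lactone are stable to these conditions.

**Compound list**

1 | but-3-en-1-ylmagnesium bromide | C=CCC[Mg]Br | starting material
2 | propyne | CC#C | starting material
3 | iodine (I2) | II | starting material
4 | (1Z)-(2-methylhexa-1,5-dien-1-yl)copper (MgBr2 complex) | [Cu]/C=C(/C)CCC=C | intermediate
5 | (1Z)-1-iodo-2-methylhexa-1,5-diene | I/C=C(/C)CCC=C | intermediate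
6 | (2S)-but-3-ene-1,2-diol | C=C[C@H](O)CO | starting material
7 | tert-butyldimethylsilyl chloride | CC(C)(C)[Si](C)(C)Cl | starting material
8 | (2S)-1,2-bis[(tert-butyldimethylsilyl)oxy]but-3-ene | C=C[C@H](O[Si](C)(C)C(C)(C)C)CO[Si](C)(C)C(C)(C)C | intermediate
9 | 4,4,5,5-tetramethyl-2-vinyl-1,3,2-dioxaborolane | C=CB1OC(C)(C)C(C)(C)O1 | starting material
10 | 2-[(1E,3S)-3,4-bis[(tert-butyldimethylsilyl)oxy]but-1-en-1-yl]-4,4,5,5-tetramethyl-1,3,2-dioxaborolane | CC1(C)OB(/C=C/[C@H](O[Si](C)(C)C(C)(C)C)CO[Si](C)(C)C(C)(C)C)OC1(C)C | intermediate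
11 | (2S,3E,5Z)-1,2-bis[(tert-butyldimethylsilyl)oxy]-6-methyldeca-3,5,9-triene | C=CCC/C(C)=C\C=C\[C@H](O[Si](C)(C)C(C)(C)C)CO[Si](C)(C)C(C)(C)C | intermediate
12 | 2-bromoprop-2-enoic acid | C=C(Br)C(=O)O | starting material
13 | (4S,5R)-4-[(1S)-1,2-bis[(tert-butyldimethylsilyl)oxy]ethyl]-3-methylidene-5-[(1Z)-2-methylhexa-1,5-dien-1-yl]oxolan-2-one | C=C1C(=O)O[C@H](/C=C(/C)CCC=C)[C@H]1[C@H](O[Si](C)(C)C(C)(C)C)CO[Si](C)(C)C(C)(C)C | intermediate
14 | prop-2-enal (acrolein) | C=CC=O | starting material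
15 | (2E,6Z)-7-[(2R,3S)-3-[(1S)-1,2-bis[(tert-butyldimethylsilyl)oxy]ethyl]-4-methylidene-5-oxooxolan-2-yl]-6-methylhepta-2,6-dienal | C=C1C(=O)O[C@H](/C=C(/C)CC/C=C/C=O)[C@H]1[C@H](O[Si](C)(C)C(C)(C)C)CO[Si](C)(C)C(C)(C)C | intermediate
16 | (2Z,6Z)-7-[(2R,3S)-3-[(1S)-1,2-bis[(tert-butyldimethylsilyl)oxy]ethyl]-4-methylidene-5-oxooxolan-2-yl]-2-iodo-6-methylhepta-2,6-dienal | C=C1C(=O)O[C@H](/C=C(/C)CC/C=C(\I)C=O)[C@H]1[C@H](O[Si](C)(C)C(C)(C)C)CO[Si](C)(C)C(C)(C)C | intermediate
17 | trimethyl orthoformate | COC(OC)OC | starting material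
18 | (4S,5R)-4-[(1S)-1,2-bis[(tert-butyldimethylsilyl)oxy]ethyl]-5-[(1Z,5Z)-6-iodo-7,7-dimethoxy-2-methylhepta-1,5-dien-1-yl]-3-methylideneoxolan-2-one | C=C1C(=O)O[C@H](/C=C(/C)CC/C=C(\I)C(OC)OC)[C@H]1[C@H](O[Si](C)(C)C(C)(C)C)CO[Si](C)(C)C(C)(C)C | intermediate
19 | (4S,5R)-4-[(1S)-1-[(tert-butyldimethylsilyl)oxy]-2-hydroxyethyl]-5-[(1Z,5Z)-6-iodo-7,7-dimethoxy-2-methylhepta-1,5-dien-1-yl]-3-methylideneoxolan-2-one | C=C1C(=O)O[C@H](/C=C(/C)CC/C=C(\I)C(OC)OC)[C@H]1[C@H](O[Si](C)(C)C(C)(C)C)CO | intermediate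
20 | (2S)-2-[(tert-butyldimethylsilyl)oxy]-2-[(2R,3S)-2-[(1Z,5Z)-6-iodo-7,7-dimethoxy-2-methylhepta-1,5-dien-1-yl]-4-methylidene-5-oxooxolan-3-yl]acetaldehyde | C=C1C(=O)O[C@H](/C=C(/C)CC/C=C(\I)C(OC)OC)[C@H]1[C@H](O[Si](C)(C)C(C)(C)C)C=O | intermediate
21 | (3aS,4S,5S,6E,10Z,11aR)-4-[(tert-butyldimethylsilyl)oxy]-6-(dimethoxymethyl)-5-hydroxy-10-methyl-3-methylidene-3a,4,5,8,9,11a-hexahydrocyclodeca[b]furan-2(3H)-one | C=C1C(=O)O[C@@H]2/C=C(/C)CC/C=C(/C(OC)OC)[C@H](O)[C@@H](O[Si](C)(C)C(C)(C)C)[C@@H]12 | intermediate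
22 | (3aR,4S,5S,6E,10Z,11aR)-6-(dimethoxymethyl)-4,5-dihydroxy-10-methyl-3-methylidene-3a,4,5,8,9,11a-hexahydrocyclodeca[b]furan-2(3H)-one | C=C1C(=O)O[C@@H]2/C=C(/C)CC/C=C(/C(OC)OC)[C@H](O)[C@@H](O)[C@@H]12 | intermediate
23 | 2-methylpropanoic anhydride | CC(C)C(=O)OC(=O)C(C)C | starting material
24 | (3aS,4S,5S,6E,10Z,11aR)-6-(dimethoxymethyl)-10-methyl-3-methylidene-2-oxo-2,3,3a,4,5,8,9,11a-octahydrocyclodeca[b]furan-4,5-diyl bis(2-methylpropanoate) | C=C1C(=O)O[C@@H]2/C=C(/C)CC/C=C(/C(OC)OC)[C@H](OC(=O)C(C)C)[C@@H](OC(=O)C(C)C)[C@@H]12 | intermediate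
25 | water | O | starting material
26 | (3aS,4S,5S,6E,10Z,11aR)-6-formyl-10-methyl-3-methylidene-2-oxo-2,3,3a,4,5,8,9,11a-octahydrocyclodeca[b]furan-4,5-diyl bis(2-methylpropanoate) (CNP0305839.3) | C=C1C(=O)O[C@@H]2/C=C(/C)CC/C=C(/C=O)[C@H](OC(=O)C(C)C)[C@@H](OC(=O)C(C)C)[C@@H]12 | target

**Step count and risks**

Total step count: 13. Longest linear sequence: 12 steps (6 → 8 → 10 → 11 → 13 → 15 → 16 → 19 → 20 → 21 → 22 → 24 → 26).

The three steps most likely to fail:

Step 5. The carboxylate may close on the face of the allyl unit opposite to palladium, or the weak allylic strain of the E alkene may give low face selectivity at C7; either would erode the 6,7-trans and 7,8-erythro outcome. The fallback changes the diene geometry and the closure mode and sets out from 10 and 5. Addition of iodine monochloride to 10 followed by NaOMe (anti elimination, inversion of alkene geometry) should give (1Z,3S)-3,4-bis[(tert-butyldimethylsilyl)oxy]-1-iodobut-1-ene F1. Iodine–lithium exchange on 5 (t-BuLi, −78 °C) and ZnCl2 should give (1Z)-(2-methylhexa-1,5-dien-1-yl)zinc chloride F2. Negishi coupling of F1 with F2 (Pd(PPh3)4, THF) should give (2S,3Z,5Z)-1,2-bis[(tert-butyldimethylsilyl)oxy]-6-methyldeca-3,5,9-triene F3. Annulation of F3 with 12 under chloride-rich conditions (Pd(OAc)2, n-Bu4NCl, NaHCO3, DMF, 60 °C), in which the free carboxylate attacks anti to palladium, should turn the 6Z alkene into the same 6,7-trans lactone, and the stronger allylic strain of the Z alkene should sharpen the face selectivity at C7. The route is rejoined at 13.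

Step 10. Reagent control in the ring-closing carbonyl addition may be weak or mismatched, so that the C9 carbinol forms with low selectivity. The fallback sets out from 20 and separates ring closure from the setting of C9. Ligand-free cyclisation (CrCl2, NiCl2 cat., DMSO/THF, high dilution) is accepted as a mixture of 21 and its C9 epimer (3aS,4S,5R,6E,10Z,11aR)-4-[(tert-butyldimethylsilyl)oxy]-6-(dimethoxymethyl)-5-hydroxy-10-methyl-3-methylidene-3a,4,5,8,9,11a-hexahydrocyclodeca[b]furan-2(3H)-one F4. Dess–Martin oxidation of the mixture should give the single enone (3aS,4S,6Z,10Z,11aR)-4-[(tert-butyldimethylsilyl)oxy]-6-(dimethoxymethyl)-10-methyl-3-methylidene-3a,4,9,11a-tetrahydrocyclodeca[b]furan-2,5(3H,8H)-dione F5. Corey–Bakshi–Shibata reduction of F5 (oxazaborolidine catalyst, catecholborane, toluene, −78 °C, catalyst antipode chosen for 9S) should return the route to 21.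

Step 3. The cross-metathesis may stall at the hindered allylic silyl ether while the vinyl boronate homodimerises. The fallback sets out from 8 and builds the boronate by olefination instead. Ozonolysis of 8 (O3, CH2Cl2, −78 °C; PPh3) should give (2R)-2,3-bis[(tert-butyldimethylsilyl)oxy]propanal F6. Takai–Utimoto-type boryl olefination of F6 with pinacol (dichloromethyl)boronate (CrCl2, LiI, THF) should give the (E)-alkenyl boronate, and the route is rejoined at 10.

**Further compounds**

F1 | step 5 | (1Z,3S)-3,4-bis[(tert-butyldimethylsilyl)oxy]-1-iodobut-1-ene | I/C=C\[C@H](O[Si](C)(C)C(C)(C)C)CO[Si](C)(C)C(C)(C)C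
F2 | step 5 | (1Z)-(2-methylhexa-1,5-dien-1-yl)zinc chloride | Cl[Zn]/C=C(/C)CCC=C
F3 | step 5 | (2S,3Z,5Z)-1,2-bis[(tert-butyldimethylsilyl)oxy]-6-methyldeca-3,5,9-triene | C=CCC/C(C)=C\C=C/[C@H](O[Si](C)(C)C(C)(C)C)CO[Si](C)(C)C(C)(C)C
F4 | step 10 | (3aS,4S,5R,6E,10Z,11aR)-4-[(tert-butyldimethylsilyl)oxy]-6-(dimethoxymethyl)-5-hydroxy-10-methyl-3-methylidene-3a,4,5,8,9,11a-hexahydrocyclodeca[b]furan-2(3H)-one | C=C1C(=O)O[C@@H]2/C=C(/C)CC/C=C(/C(OC)OC)[C@@H](O)[C@@H](O[Si](C)(C)C(C)(C)C)[C@@H]12
F5 | step 10 | (3aS,4S,6Z,10Z,11aR)-4-[(tert-butyldimethylsilyl)oxy]-6-(dimethoxymethyl)-10-methyl-3-methylidene-3a,4,9,11a-tetrahydrocyclodeca[b]furan-2,5(3H,8H)-dione | C=C1C(=O)O[C@@H]2/C=C(/C)CC/C=C(/C(OC)OC)C(=O)[C@@H](O[Si](C)(C)C(C)(C)C)[C@@H]12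
F6 | step 3 | (2R)-2,3-bis[(tert-butyldimethylsilyl)oxy]propanal | O=C[C@H](O[Si](C)(C)C(C)(C)C)CO[Si](C)(C)C(C)(C)C
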